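## The problem

Betaethrin A (26) is an achiral diaryl ether. Ring A is a methyl benzoate with CO2CH3 at C1, OH at C2, CH3 at C4 and the ether oxygen at C6; that oxygen is bonded to C1′ of ring B, which carries OH at C2′, OCH3 at C4′ and CH2OAc at C6′. There is no stereocentre, so nothing has to be set or relayed, and the difficulty lies in connectivity and in keeping similar functions apart. The C6–O–C1′ link is tri-ortho-substituted (the ring B oxygen sits between C2′–O and C6′–CH2, the ring A carbon next to the ester), which is where copper- or palladium-catalysed etherification of a preformed 2-halobenzoate with a hindered phenol is slowest. Two phenols, two different esters and one benzylic oxygen must be differentiated purely by the order of events. The sensitive points are the benzylic acetate (cleaved by hydroxide or alkoxide, ionised by strong Lewis acids, transferred to a neighbouring phenoxide if installed too early), the electron-rich ring B phenol (oxidation, alkylation by formaldehyde equivalents during acetal removal) and the ring A ester/ring B benzylic oxygen pair, which can close to an eight-membered lactone under base. The enabling feature is the contiguous triad C6 (O-aryl), C1 (CO2CH3), C2 (OH) of ring A with CH3 para to the carboxyl: this is the pattern left when an oxygen nucleophile and then a one-carbon electrophile add across the triple bond of a 3-oxygenated 5-methylbenzyne, the oxygen substituent deciding which end receives which partner.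

## Retrosynthesis

Endgame, 26 back to 22. The last bonds cut are the two O–CH2OCH3 bonds of bis-acetal 25, so that both phenols stay masked while the benzylic hydroxyl of 24 is the only one open to acetylation. Alcohol 24 comes from silyl ether 23, and the methyl ester of 23 from acid 22 by carboxylate alkylation. The acetate is placed after the coupling because an acetate next to a free ring B phenoxide would migrate. The ester is methylated before desilylation so that no free acid and alcohol ever coexist across the ether bridge. The forward steps must be mild and orthogonal: carboxylate alkylation, buffered fluoride, acylation, and a non-protic acetal cleavage that spares the benzylic acetate.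

Key disconnection, 22 to 9, 16 and 17. Two bonds at adjacent ring A carbons are cut at once: C6–O (to ring B) and C1–CO2H. This leads back to ortho-silylaryl triflate 9 (the source of aryne 19), phenol 16 and carbon dioxide 17. The neighbouring cut, C6–O alone with the carboxyl already in place, would require coupling a 2,6-disubstituted phenol with a 2,6-disubstituted halobenzoate at a hindered sp2 carbon. Cutting both bonds replaces that carbon by an unhindered, strongly electrophilic aryne carbon and uses the resulting carbanion 20 to bring in the carboxyl. The precursors are far simpler: one trisubstituted and one tetrasubstituted benzene plus a gas. The forward reaction must add the oxygen distal to the methoxymethoxy group and then trap the aryl anion with CO2 faster than any proton reaches it.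

Ring A precursor, 9 back to 1. The C–OTf bond of 9 is traced to silylphenol 8 and carbamate 7. The C2–Si bond is cut next, leading to carbamate 3, in which the carbamate and the methoxymethoxy group flank the same ortho carbon and cooperate in directing metalation. Cutting the carbamate and one acetal gives 2 and then orcinol 1. The alternative of brominating orcinol to set up a halogen–metal exchange would functionalise C4 and not C2, so directed metalation between the oxygens is the regiochemically secure choice. The forward sequence needs a mono-protection of a symmetric diol and a carbamate that can be removed without acid, since the aryl–silicon bond between two oxygens is prone to protodesilylation.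

Ring B precursor, 16 back to 10. The O–Si bond is cut to give diol 15, which comes from aldehyde 14 by reduction. The O–CH2OCH3 bond of 14 is cut to catechol 12, the C3–O bond to bromide 11, and the C–Br bond to commercial 2-hydroxy-5-methoxybenzaldehyde 10. The para OH/OCH3 relationship and the formyl carbon are already present in 10, and its only activated free position is the one that needs the new oxygen. The forward steps must brominate at that position, exchange Br for OH, alkylate the catechol at the oxygen remote from the formyl group, and silylate the primary alcohol in preference to the hindered phenol.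

## Roads not taken

Alternative 1: The cut is the C1′–C6′ bond of ring B, which unravels the ring into an acyclic aryloxymethyl triketone A1 carrying the ring A benzoate. Forward, base-induced intramolecular aldol addition of the aryloxy-bearing methylene to the terminal ketone, dehydration and enolisation would give resorcinol A2. Its merit is that the diaryl ether oxygen is introduced by ordinary O-alkylation of a ring A phenol, so no hindered aryl–oxygen bond has to be forged at all; in that respect it is better than the chosen plan. The weak points are several. A1 is a sensitive polycarbonyl chain needing polyanion acylation chemistry. The nucleophilic carbon is the least acidic methylene of the chain, so O-cyclisation to a pyranone and the alternative aldol from the acetal-bearing terminus compete. A2 emerges with two free phenols (C2′ and C4′) that must be told apart for mono-methylation. The acetal then still has to be hydrolysed, reduced and acetylated. The chosen plan sets against this stable aromatic partners whose oxygen pattern is fixed before the union, and a shorter endgame.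

Alternative 2: Four ring B bonds are cut (C5′–C6′, C2′–C3′, C4′–C5′, C1′–C2′), leading to the aryloxy-substituted unsaturated diazoketone A3 and methoxyacetylene A4. Forward, irradiation of A3 gives a vinylketene by Wolff rearrangement; cycloaddition with A4, four-electron ring opening and six-electron electrocyclisation deliver phenol A5. The merits are real: the benzannulation is a known reaction type with predictable regiochemistry, and A5 has C2′–OH free and C4′–OCH3 in place, which saves one acetal and its removal. The weak points are the linear multistep construction of A3 with the ring A ester on board (enol ether formation, diazo transfer next to a benzoate), the donor-substituted and hydrolytically labile aryl vinyl ether, the volatile and unstable A4, and a photochemical step late in a linear sequence. The chosen plan is less precedented at its key step but more convergent, avoids diazo and photochemistry, and draws both rings from cheap aromatics.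

Alternative 3: The cut is through ring A (C1–C6 and C4–C5), giving the ester-activated 4-(methoxymethoxy)-6-methyl-2-pyranone A6 and the ethynyl ether A7 of phenol 16. Forward, cycloaddition across C3/C6 of A6 followed by loss of carbon dioxide (17) from the bridged lactone would give benzoate A8, which is identical with ester 23 of the chosen route, so the endgames coincide. Its merits are a known reaction class, matched polarisation of the two partners and direct delivery of the methyl ester. Its weak points are the two extra strongly basic steps needed to turn the hindered phenol 16 into A7, the hydration and oligomerisation to which aryl ynol ethers are prone, and the 4-alkoxy donor on A6, which lowers its reactivity as an electron-poor diene and calls for heating that A7 may not tolerate. On precedent this road is the stronger one. The chosen plan offers in return direct use of 16, a reaction at or below room temperature, and a fallback that reaches the same ester 23.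

Key step: step 10

Step 1
Reactants: 1 orcinol (5-methylbenzene-1,3-diol)
Product: 2 3-(methoxymethoxy)-5-methylphenol
Conditions: MOMCl (1.0 equiv), K2CO3, acetone, 0 °C → rt; 1 used in threefold excess
Reagents that add atoms: chloromethyl methyl ether, COCCl
Why: Williamson-type O-alkylation of a phenoxide; the excess of the symmetric diol should make mono-etherification dominant, and the surplus water-soluble 1 is washed out and recovered.

Step 2
Reactants: 2 3-(methoxymethoxy)-5-methylphenol
Product: 3 3-(methoxymethoxy)-5-methylphenyl N-isopropylcarbamate
Conditions: i-PrNCO, Et3N (cat.), CH2Cl2, rt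
Reagents that add atoms: isopropyl isocyanate, CC(C)N=C=O
Why: Amine-catalysed addition of a phenol to an isocyanate (carbamoylation); the N-monoalkyl carbamate is a strong directing group that can later be removed under base without acid.

Step 3
Reactants: 3 3-(methoxymethoxy)-5-methylphenyl N-isopropylcarbamate
Product: 7 3-(methoxymethoxy)-5-methyl-2-(trimethylsilyl)phenyl N-isopropylcarbamate, via N-silyl carbamate 4 (not isolated), via aryllithium 5 (not isolated), via N-silyl C-silyl carbamate 6 (not isolated)
Conditions: TBSOTf, TMEDA, Et2O, 0 °C → rt; n-BuLi, TMEDA, −78 °C; TMSCl, −78 °C → rt; aq NH4Cl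
Reagents that add atoms: chlorotrimethylsilane, C[Si](C)(C)Cl
Why: Directed ortho-metalation; transient N-silylation masks the N–H, the carbamate and the methoxymethoxy group jointly direct lithiation to the carbon between them, TMSCl silylates that carbon, and the N–Si bond is hydrolysed on work-up.

Step 4
Reactants: 7 3-(methoxymethoxy)-5-methyl-2-(trimethylsilyl)phenyl N-isopropylcarbamate
Product: 9 3-(methoxymethoxy)-5-methyl-2-(trimethylsilyl)phenyl trifluoromethanesulfonate, via silylphenol 8 (not isolated)
Conditions: DBU, Et2NH, MeCN, 40 °C; then PhNTf2, rt
Reagents that add atoms: N-phenylbis(trifluoromethanesulfonimide), O=S(=O)(N(c1ccccc1)S(=O)(=O)C(F)(F)F)C(F)(F)F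
Why: E1cB cleavage of the N-monoalkyl carbamate (the expelled isocyanate is trapped by Et2NH) followed by O-triflation of the phenoxide in the same flask; the wholly basic medium should avoid protodesilylation of the electron-rich aryl silane.

Step 5
Reactants: 10 2-hydroxy-5-methoxybenzaldehyde
Product: 11 3-bromo-2-hydroxy-5-methoxybenzaldehyde
Conditions: Br2, NaOAc, AcOH, rt
Reagents that add atoms: bromine, BrBr
Why: Electrophilic aromatic bromination; C3 is ortho to the phenol and meta to the formyl group, and the para position of the phenol is blocked by OCH3.

Step 6
Reactants: 11 3-bromo-2-hydroxy-5-methoxybenzaldehyde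
Product: 12 2,3-dihydroxy-5-methoxybenzaldehyde
Conditions: NaOH (aq), Cu powder (cat.), reflux, N2; then HCl (aq)
Reagents that add atoms: sodium hydroxide, [Na+].[OH-]
Why: Copper-mediated (Ullmann-type) hydroxylation of an ortho-bromophenoxide, the transformation long used on bromo hydroxybenzaldehydes; the phenoxide form protects the aldehyde from Cannizzaro reaction and inert gas protects the catechol from oxidation.

Step 7
Reactants: 12 2,3-dihydroxy-5-methoxybenzaldehyde
Product: 14 2-hydroxy-5-methoxy-3-(methoxymethoxy)benzaldehyde, via disodium catecholate 13 (not isolated)
Conditions: NaH (2.1 equiv), DMF, 0 °C → rt; MOMCl (1.0 equiv), 0 °C; aq NH4Cl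
Reagents that add atoms: chloromethyl methyl ether, COCCl
Why: Regioselective mono-O-alkylation of a catechol dianion; the O-2 oxide is delocalised into the ortho formyl group and chelated, so the more basic O-3 oxide should take the single equivalent of electrophile.

Step 8
Reactants: 14 2-hydroxy-5-methoxy-3-(methoxymethoxy)benzaldehyde
Product: 15 2-(hydroxymethyl)-4-methoxy-6-(methoxymethoxy)phenol
Conditions: NaBH4, MeOH–THF, 0 °C
Reagents that add atoms: none
Why: Borohydride reduction of an aryl aldehyde; the acetal and ethers are inert, and a neutral work-up avoids ortho-quinone methide formation from the salicyl alcohol.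

Step 9
Reactants: 15 2-(hydroxymethyl)-4-methoxy-6-(methoxymethoxy)phenol
Product: 16 2-(tert-butyldimethylsilyloxymethyl)-4-methoxy-6-(methoxymethoxy)phenol
Conditions: TBSCl (1.05 equiv), imidazole, CH2Cl2, 0 °C
Reagents that add atoms: tert-butyldimethylsilyl chloride, CC(C)(C)[Si](C)(C)Cl
Why: Chemoselective silylation of a primary benzylic alcohol in the presence of a 2,6-disubstituted phenol, as is standard for salicyl alcohols; the hindered phenol reacts much more slowly with the bulky silyl chloride.

Step 10
Reactants: 9 3-(methoxymethoxy)-5-methyl-2-(trimethylsilyl)phenyl trifluoromethanesulfonate; 16 2-(tert-butyldimethylsilyloxymethyl)-4-methoxy-6-(methoxymethoxy)phenol; 17 carbon dioxide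
Product: 22 2-[2-(tert-butyldimethylsilyloxymethyl)-4-methoxy-6-(methoxymethoxy)phenoxy]-6-(methoxymethoxy)-4-methylbenzoic acid, via potassium phenoxide 18 (not isolated), via aryne 19 (not isolated), via arylpotassium 20 (not isolated), via potassium carboxylate 21 (not isolated)
Conditions: 16, KH (1.05 equiv), THF, 0 °C; 18-crown-6, spray-dried KF, CO2 (1 atm), then 9 (1.3 equiv) added slowly, 0 °C → rt; cold aq KHSO4 to pH 4
Reagents that add atoms: none
Why: Proposed new method: KH converts phenol 16 into the proton-free potassium phenoxide 18 (H2 is the only by-product), and fluoride from KF/18-crown-6 attacks the SiMe3 group of 9 so that loss of triflate releases aryne 19 slowly in the presence of 18 and dissolved CO2. The phenoxide oxygen should add to the aryne carbon remote from the methoxymethoxy group (the future C6), because the inductively withdrawing oxygen on the neighbouring carbon distorts the triple bond toward distal attack and stabilises the carbanion developing next to it; this is the general regiochemistry of 3-alkoxybenzynes and the remote 5-methyl group should not disturb it. The resulting aryl anion 20, flanked by the aryloxy and methoxymethoxy oxygens, is a stabilised 2,6-dioxygenated carbanion that should capture the small linear electrophile CO2 to give carboxylate 21, which is acidified to 22. The closest known reactions are the fluoride-induced O-arylation of phenols by ortho-silylaryl triflates (same C–O bond, but the anion is protonated), the KF/18-crown-6 three-component coupling of arynes, amines and CO2 (same C–C bond, nitrogen nucleophile), and the classical addition of organolithiums to 3-alkoxybenzynes followed by carboxylation. No ring is closed and no stereocentre is formed. The step needs regioselectivity in the addition, which the 3-methoxymethoxy substituent secures, and chemoselectivity for carboxylation over protonation, which is secured by preforming the phenoxide, by using THF in place of the C–H acidic acetonitrile, and by keeping CO2 in large excess over the slowly generated aryne. The di-ortho-substituted phenoxide is no handicap here because it attacks an unencumbered, highly electrophilic aryne carbon and not a substituted aryl halide.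

Step 11
Reactants: 22 2-[2-(tert-butyldimethylsilyloxymethyl)-4-methoxy-6-(methoxymethoxy)phenoxy]-6-(methoxymethoxy)-4-methylbenzoic acid
Product: 23 methyl 2-[2-(tert-butyldimethylsilyloxymethyl)-4-methoxy-6-(methoxymethoxy)phenoxy]-6-(methoxymethoxy)-4-methylbenzoate
Conditions: MeI, K2CO3, DMF, rt
Reagents that add atoms: iodomethane, CI
Why: SN2 alkylation of the carboxylate, which bypasses the hindered carbonyl of a 2,6-disubstituted benzoic acid; no other acidic O–H is present.

Step 12
Reactants: 23 methyl 2-[2-(tert-butyldimethylsilyloxymethyl)-4-methoxy-6-(methoxymethoxy)phenoxy]-6-(methoxymethoxy)-4-methylbenzoate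
Product: 24 methyl 2-[2-(hydroxymethyl)-4-methoxy-6-(methoxymethoxy)phenoxy]-6-(methoxymethoxy)-4-methylbenzoate
Conditions: TBAF, AcOH (1:1), THF, 0 °C → rt
Reagents that add atoms: none
Why: Fluoride desilylation of a primary silyl ether; acetic acid buffering keeps the benzylic oxygen protonated so that it should not attack the ring A ester to form the eight-membered lactone.

Step 13
Reactants: 24 methyl 2-[2-(hydroxymethyl)-4-methoxy-6-(methoxymethoxy)phenoxy]-6-(methoxymethoxy)-4-methylbenzoate
Product: 25 methyl 2-[2-(acetoxymethyl)-4-methoxy-6-(methoxymethoxy)phenoxy]-6-(methoxymethoxy)-4-methylbenzoate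
Conditions: Ac2O, pyridine, DMAP (cat.), CH2Cl2, 0 °C → rt
Reagents that add atoms: acetic anhydride, CC(=O)OC(C)=O
Why: DMAP-catalysed acylation of the only free hydroxyl group; both phenols are still masked as acetals, so no selectivity question arises.

Step 14
Reactants: 25 methyl 2-[2-(acetoxymethyl)-4-methoxy-6-(methoxymethoxy)phenoxy]-6-(methoxymethoxy)-4-methylbenzoate
Product: 26 betaethrin A, methyl 2-[2-(acetoxymethyl)-6-hydroxy-4-methoxyphenoxy]-6-hydroxy-4-methylbenzoate
Conditions: ZnBr2, n-PrSH, CH2Cl2, 0 °C
Reagents that add atoms: none
Why: Lewis acid-assisted cleavage of aryl methoxymethyl ethers with a thiol as cation trap; the thiol should capture the methoxymethyl fragment before it can alkylate the electron-rich ring B, and the short, cold, non-protic conditions should leave the methyl ester and benzylic acetate intact.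

Compound list

1 | orcinol (5-methylbenzene-1,3-diol) | Cc1cc(O)cc(O)c1 | starting material
2 | 3-(methoxymethoxy)-5-methylphenol | COCOc1cc(C)cc(O)c1 | intermediate
3 | 3-(methoxymethoxy)-5-methylphenyl N-isopropylcarbamate | COCOc1cc(C)cc(OC(=O)NC(C)C)c1 | intermediate
4 | 3-(methoxymethoxy)-5-methylphenyl N-(tert-butyldimethylsilyl)-N-isopropylcarbamate (not isolated) | COCOc1cc(C)cc(OC(=O)N(C(C)C)[Si](C)(C)C(C)(C)C)c1 | intermediate
5 | [2-{[N-(tert-butyldimethylsilyl)-N-isopropylcarbamoyl]oxy}-6-(methoxymethoxy)-4-methylphenyl]lithium (not isolated) | COCOc1cc(C)cc(OC(=O)N(C(C)C)[Si](C)(C)C(C)(C)C)c1[Li] | intermediate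
6 | 3-(methoxymethoxy)-5-methyl-2-(trimethylsilyl)phenyl N-(tert-butyldimethylsilyl)-N-isopropylcarbamate (not isolated) | COCOc1cc(C)cc(OC(=O)N(C(C)C)[Si](C)(C)C(C)(C)C)c1[Si](C)(C)C | intermediate
7 | 3-(methoxymethoxy)-5-methyl-2-(trimethylsilyl)phenyl N-isopropylcarbamate | COCOc1cc(C)cc(OC(=O)NC(C)C)c1[Si](C)(C)C | intermediate
8 | 3-(methoxymethoxy)-5-methyl-2-(trimethylsilyl)phenol (not isolated) | COCOc1cc(C)cc(O)c1[Si](C)(C)C | intermediate
9 | 3-(methoxymethoxy)-5-methyl-2-(trimethylsilyl)phenyl trifluoromethanesulfonate | COCOc1cc(C)cc(OS(=O)(=O)C(F)(F)F)c1[Si](C)(C)C | intermediate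
10 | 2-hydroxy-5-methoxybenzaldehyde | COc1ccc(O)c(C=O)c1 | starting material
11 | 3-bromo-2-hydroxy-5-methoxybenzaldehyde | COc1cc(Br)c(O)c(C=O)c1 | intermediate
12 | 2,3-dihydroxy-5-methoxybenzaldehyde | COc1cc(O)c(O)c(C=O)c1 | intermediate
13 | disodium 3-formyl-5-methoxybenzene-1,2-diolate (not isolated) | COc1cc([O-])c([O-])c(C=O)c1.[Na+].[Na+] | intermediate
14 | 2-hydroxy-5-methoxy-3-(methoxymethoxy)benzaldehyde | COCOc1cc(OC)cc(C=O)c1O | intermediate
15 | 2-(hydroxymethyl)-4-methoxy-6-(methoxymethoxy)phenol | COCOc1cc(OC)cc(CO)c1O | intermediate
16 | 2-(tert-butyldimethylsilyloxymethyl)-4-methoxy-6-(methoxymethoxy)phenol | Oc1c(OCOC)cc(OC)cc1CO[Si](C)(C)C(C)(C)C | intermediate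
17 | carbon dioxide | O=C=O | starting material
18 | potassium 2-(tert-butyldimethylsilyloxymethyl)-4-methoxy-6-(methoxymethoxy)phenoxide (not isolated) | [K+].[O-]c1c(OCOC)cc(OC)cc1CO[Si](C)(C)C(C)(C)C | intermediate
19 | 3-(methoxymethoxy)-5-methylbenzyne (1,2-didehydro-3-(methoxymethoxy)-5-methylbenzene, not isolated) | COCOC1=CC(C)=CC#C1 | intermediate
20 | [2-[2-(tert-butyldimethylsilyloxymethyl)-4-methoxy-6-(methoxymethoxy)phenoxy]-6-(methoxymethoxy)-4-methylphenyl]potassium (not isolated) | COCOc1cc(C)cc(Oc2c(OCOC)cc(OC)cc2CO[Si](C)(C)C(C)(C)C)c1[K] | intermediate
21 | potassium 2-[2-(tert-butyldimethylsilyloxymethyl)-4-methoxy-6-(methoxymethoxy)phenoxy]-6-(methoxymethoxy)-4-methylbenzoate (not isolated) | COCOc1cc(C)cc(Oc2c(OCOC)cc(OC)cc2CO[Si](C)(C)C(C)(C)C)c1C(=O)[O-].[K+] | intermediate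
22 | 2-[2-(tert-butyldimethylsilyloxymethyl)-4-methoxy-6-(methoxymethoxy)phenoxy]-6-(methoxymethoxy)-4-methylbenzoic acid | OC(=O)c1c(OCOC)cc(C)cc1Oc1c(OCOC)cc(OC)cc1CO[Si](C)(C)C(C)(C)C | intermediate
23 | methyl 2-[2-(tert-butyldimethylsilyloxymethyl)-4-methoxy-6-(methoxymethoxy)phenoxy]-6-(methoxymethoxy)-4-methylbenzoate | COC(=O)c1c(OCOC)cc(C)cc1Oc1c(OCOC)cc(OC)cc1CO[Si](C)(C)C(C)(C)C | intermediate
24 | methyl 2-[2-(hydroxymethyl)-4-methoxy-6-(methoxymethoxy)phenoxy]-6-(methoxymethoxy)-4-methylbenzoate | COC(=O)c1c(OCOC)cc(C)cc1Oc1c(OCOC)cc(OC)cc1CO | intermediate
25 | methyl 2-[2-(acetoxymethyl)-4-methoxy-6-(methoxymethoxy)phenoxy]-6-(methoxymethoxy)-4-methylbenzoate | COC(=O)c1c(OCOC)cc(C)cc1Oc1c(OCOC)cc(OC)cc1COC(C)=O | intermediate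
26 | betaethrin A, methyl 2-[2-(acetoxymethyl)-6-hydroxy-4-methoxyphenoxy]-6-hydroxy-4-methylbenzoate | COC(=O)c1c(O)cc(C)cc1Oc1c(O)cc(OC)cc1COC(C)=O | target

Step count and risks

Total: 14 steps. Longest linear sequence: 10 steps (steps 5 to 14, from aldehyde 10); the ring A branch (steps 1 to 4) joins at step 10.

Step 10 (key step, proposed new method).
- What may go wrong: the aryl anion 20 may be protonated before it meets CO2, giving the des-carboxy diaryl ether.
- The phenoxide may be diverted into its carbonate, whose addition to the aryne and acyl shift would lead to an aryl salicylate instead of the ether acid.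
- Fluoride may slowly cleave the silyl ether and release a competing alkoxide.
- Fallback (known chemistry): form the ether by Ullmann coupling with a ring A bromide that already carries the ester, setting out from phenol 16. Commercial 3-bromo-5-methylphenol F1 is protected with MOMCl/i-Pr2NEt to give 1-bromo-3-(methoxymethoxy)-5-methylbenzene F2. Lithium diisopropylamide in THF at −78 °C deprotonates F2 between Br and the acetal oxygen, and ClCO2Me gives methyl 2-bromo-6-(methoxymethoxy)-4-methylbenzoate F3. Coupling of F3 with 16 (CuI, picolinic acid, K3PO4, DMSO, 90 °C) would give ester 23 directly, where the route is rejoined for steps 12 to 14.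

Step 3.
- What may go wrong: the silyl triflate used for N-silylation may activate and remove the methoxymethyl acetal, or lithiation may occur between the carbamate and the methyl group instead of between the two oxygens.
- Fallback: a tertiary carbamate that needs no N-protection and is removed reductively, setting out from phenol 2. ClCONEt2/NaH gives 3-(methoxymethoxy)-5-methylphenyl N,N-diethylcarbamate F4. s-BuLi/TMEDA in THF at −78 °C, then TMSCl, gives 3-(methoxymethoxy)-5-methyl-2-(trimethylsilyl)phenyl N,N-diethylcarbamate F5. LiAlH4 in THF cleaves the carbamate to silylphenol 8, which is triflated with PhNTf2 and base as in the second stage of step 4 to return to 9.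

Step 7.
- What may go wrong: alkylation at the formyl-flanked oxygen or at both oxygens, giving inseparable regioisomers.
- Fallback: from 12, excess MOMCl/i-Pr2NEt gives 5-methoxy-2,3-bis(methoxymethoxy)benzaldehyde F6. The acetal ortho to the formyl group, activated by chelation to the carbonyl, is then removed selectively with dilute HCl in THF–H2O at room temperature, returning to 14.

Step 14.
- What may go wrong: Lewis acid ionisation of the benzylic acetate with substitution by the thiol, incomplete cleavage of the ring B acetal, or ring alkylation by the methoxymethyl fragment.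
- Fallback: change the order of events, setting out from ester 23. Aqueous HCl in THF at 40 °C removes the silyl ether and both acetals in one operation to give methyl 2-hydroxy-6-[2-hydroxy-6-(hydroxymethyl)-4-methoxyphenoxy]-4-methylbenzoate F7. Lipase-catalysed transesterification with vinyl acetate (immobilised Candida antarctica lipase B, THF, 40 °C) acylates the primary benzylic hydroxyl and not the phenols, arriving at 26.

Further compounds

F1 | step 10 | 3-bromo-5-methylphenol | Cc1cc(O)cc(Br)c1
F2 | step 10 | 1-bromo-3-(methoxymethoxy)-5-methylbenzene | COCOc1cc(C)cc(Br)c1
F3 | step 10 | methyl 2-bromo-6-(methoxymethoxy)-4-methylbenzoate | COC(=O)c1c(Br)cc(C)cc1OCOC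
F4 | step 3 | 3-(methoxymethoxy)-5-methylphenyl N,N-diethylcarbamate | CCN(CC)C(=O)Oc1cc(C)cc(OCOC)c1
F5 | step 3 | 3-(methoxymethoxy)-5-methyl-2-(trimethylsilyl)phenyl N,N-diethylcarbamate | CCN(CC)C(=O)Oc1cc(C)cc(OCOC)c1[Si](C)(C)C
F6 | step 7 | 5-methoxy-2,3-bis(methoxymethoxy)benzaldehyde | COCOc1cc(OC)cc(C=O)c1OCOC
F7 | step 14 | methyl 2-hydroxy-6-[2-hydroxy-6-(hydroxymethyl)-4-methoxyphenoxy]-4-methylbenzoate | COC(=O)c1c(O)cc(C)cc1Oc1c(O)cc(OC)cc1CO
A1 | alternative 1 | methyl 2-[(7,7-dimethoxy-2,4,6-trioxoheptyl)oxy]-6-(methoxymethoxy)-4-methylbenzoate | COC(=O)c1c(OCOC)cc(C)cc1OCC(=O)CC(=O)CC(=O)C(OC)OC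
A2 | alternative 1 | methyl 2-[2-(dimethoxymethyl)-4,6-dihydroxyphenoxy]-6-(methoxymethoxy)-4-methylbenzoate | COC(=O)c1c(OCOC)cc(C)cc1Oc1c(O)cc(O)cc1C(OC)OC
A3 | alternative 2 | methyl 2-{[2-(tert-butyldimethylsilyloxymethyl)-4-diazo-3-oxobut-1-en-1-yl]oxy}-6-(methoxymethoxy)-4-methylbenzoate (alkene geometry not fixed) | COC(=O)c1c(OCOC)cc(C)cc1OC=C(CO[Si](C)(C)C(C)(C)C)C(=O)C=[N+]=[N-]
A4 | alternative 2 | methoxyacetylene | COC#C
A5 | alternative 2 | methyl 2-[2-(tert-butyldimethylsilyloxymethyl)-6-hydroxy-4-methoxyphenoxy]-6-(methoxymethoxy)-4-methylbenzoate | COC(=O)c1c(OCOC)cc(C)cc1Oc1c(O)cc(OC)cc1CO[Si](C)(C)C(C)(C)C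
A6 | alternative 3 | methyl 4-(methoxymethoxy)-6-methyl-2-oxo-2H-pyran-3-carboxylate | COC(=O)C1=C(OCOC)C=C(C)OC1=O
A7 | alternative 3 | tert-butyl{[2-(ethynyloxy)-5-methoxy-3-(methoxymethoxy)phenyl]methoxy}dimethylsilane | C#COc1c(OCOC)cc(OC)cc1CO[Si](C)(C)C(C)(C)C
A8 | alternative 3 | methyl 2-[2-(tert-butyldimethylsilyloxymethyl)-4-methoxy-6-(methoxymethoxy)phenoxy]-6-(methoxymethoxy)-4-methylbenzoate (identical with 23) | COC(=O)c1c(OCOC)cc(C)cc1Oc1c(OCOC)cc(OC)cc1CO[Si](C)(C)C(C)(C)C
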